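## Structural features

The target is a 3,4-dihydro-2H-pyran (ring atoms O1, C2–C6) whose C5=C6 enol ether is conjugated with a methyl ester on C5, forming a vinylogous carbonate. C2 carries a methyl group, C3 a hydroxymethyl group (C7), and C4 an acetic acid arm (C8–C9) esterified with the aliphatic hydroxyl of hydroxytyrosol. C2, C3 and C4 are contiguous stereocentres, (2R,3R,4S), with 2,3-trans and 3,4-trans relationships, so the methyl group and the C4 arm are cis-1,3 and the hydroxymethyl group lies on the other face. The fragile parts are the catechol (easily oxidised, most of all as a phenoxide), the acid-sensitive enol ether carbon C6, and the C7 hydroxyl, which sits 1,5 to the C9 ester carbonyl and can close a δ-lactone with loss of the phenethyl alcohol. The real difficulty is to set three adjacent ring stereocentres, of which C4 cannot be corrected by epimerisation, and to bring C7, C9 and the C5 ester to three different oxidation levels without disturbing them. The key step exploits the position of the C3–C4 bond: it is allylic to C5=C6 and α to C7. If C7 is a carboxyl carbon and C6 an acetal carbon, this bond is the one an ester-enolate [3,3] shift forms from a six-membered acetal lactone. In that lactone a 3-hydroxybutanoic acid supplies O1, C2, C3, C7 and the methyl group, and an enal equivalent supplies C6, C5, C4, C8 and C9.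

## Logic of the disconnections

22 ⇒ 21. The three O–H bonds of the catechol and of C7 are replaced by O–Si bonds. The masks make the oxidation at C9 and the esterification possible and fall in one fluoride step. The forward step must not let the freed C7 hydroxyl attack the C9 ester.

21 ⇒ 17 + 20. The C9–O ester bond is cut. This is the most convergent cut and keeps the oxidation-prone arene out of all earlier steps. It demands a neutral acylation of a primary alcohol by an unhindered acid.

20 ⇒ 19 ⇒ 18. Si–O bonds only. Full silylation followed by acid-selective release of the aliphatic oxygen distinguishes the alcohol from the two phenols without any selective first step.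

17 ⇒ 16 ⇒ 15. C9 is taken back from carboxyl to carbinol and then to its 4-methoxybenzyl ether. The arm has to travel at the alcohol level through enolate, hydride and acylation chemistry. The forward oxidation must tolerate the vinylogous carbonate and the silyl ether.

15 ⇒ 13 (through 14). The bond between C5 and the ester carbon is cut. The ester carbon can be added as an acyl cation equivalent to the nucleophilic β-carbon of a plain enol ether, which is what the key step delivers. The demand is C-acylation next to the branched C4.

13 ⇒ 12 ⇒ 11. Functional-group changes at C7 only (silyl ether, carbinol, carboxyl). The carboxyl is needed because it is what the sigmatropic step leaves at C3.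

11 ⇒ 8 (through 10 and 9). The C3–C4 bond is cut and C6 is reconnected to the acyl oxygen. This removes the ring and two stereocentres at once and leaves one carbinol centre from the chiral pool, one acetal centre and one alkene geometry. The demands are a cis acetal, a Z alkene, and generation of the ketene acetal without β-elimination.

8 ⇒ 7. The Z alkene is taken back to an alkyne, because a Z enal would not keep its geometry through acetalisation. The demand is a syn semireduction that spares the acylal.

7 ⇒ 4 + 6. Both acetal C–O bonds are cut, which separates the chiral-pool half from the achiral five-carbon half. The demand is cis-selective ring closure.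

6 ⇒ 5, and 4 ⇒ 3 ⇒ 1 + 2. These are silylation of the hydroxy acid, the bond between the alkyne terminus and the formyl carbon, and the benzyl-type ether bond. All three are routine.

## Other disconnections considered

Alternative 1: The ring oxygen is taken out (O1–C2 and O1–C6 cut, C2–C6 joined), which gives the all-trans cyclopentanone A1. In the forward direction a peracid would insert oxygen on the methyl-bearing side of the ketone and give δ-lactone A2 with retention at C2.
- In its favour: migration of the more substituted α-carbon and retention of configuration are dependable. The three trans substituents sit on a five-membered ring on which the α-methyl centre can be equilibrated.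
- Against it here: A2 has C6 at the carboxyl level and C5 as a bare methylene. The vinylogous carbonate would still need a C5 methoxycarbonylation and a selective reduction–dehydration of the lactone carbonyl beside two other esters. The tert-butyl ester would later have to be exchanged under acid that the enol ether and silyl ether tolerate poorly. A1 has no chiral-pool origin.
- Comparison: on mechanism the oxygen insertion is the equal or the better of the chosen step, since it has no strained boat and no competing fragmentation. On structure the chosen plan is better, because the shift gives the C5=C6 enol ether directly and takes C2 from 5. On step economy the alternative should be longer after its key step.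

Alternative 2: O1–C2 is cut, which opens the ring to A3, the enol of an α-formyl ester carrying an (E)-ethylidene enal. In the forward direction the enol oxygen would add 6-endo to the enal β-carbon and give aldehyde A4.
- In its favour: after closure the C5 ester, the enol ether and C7 (as a formyl group) are all present, so one hydride reduction and one silylation reach the stage of 15. This is better step economy after the key step than the chosen plan. C3 is epimerisable and the oxa-Michael addition reversible, so the all-trans isomer should build up.
- Against it here: A3 is a doubly electrophilic, enolisable 1,5-dicarbonyl compound. It can close in other ways (hemiacetal formation at the enal carbonyl, aldol condensation) and can isomerise at the ethylidene group. Its only stereocentre, C4, needs separate asymmetric chemistry and would then have to control C2 across the ring by thermodynamics alone.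
- Comparison: on mechanism the alternative is the equal or the better in simplicity, being one polar, reversible step. On structure the chosen plan is better, because C2 is fixed from the chiral pool and relayed to C3 and C4 by geometry. On step economy the alternative is better after ring closure and probably worse before it.

Alternative 3: O1–C6 and C4–C5 are both cut, leaving hydroxy enoate A5 and methyl propiolate A6. In the forward direction the C2 alkoxide would add to A6 and the resulting vinyl anion (allenolate) would close 6-exo on the enoate β-carbon to give A7, which is identical with 21.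
- In its favour: it is the most convergent plan. It forms two bonds, the ring and the whole vinylogous carbonate in one operation on a substrate that already holds the phenethyl ester, and A7 is one deprotection from the target. This is better step economy than the chosen plan. C2 and C3 would again come from the chiral pool.
- Against it here: the vinyl anion is normally protonated by the alcohol before it can cyclise, so an open-chain β-alkoxyacrylate is the likely resting point and a second polar closure from it is not available. C4 would be set in an irreversible C–C bond formation with only the adjacent C3 substituent to guide it. The aryl silyl ethers would have to survive alkoxide or nucleophilic catalysts.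
- Comparison: on structure the origin of C2 is equal, and control of C4 is better in the chosen plan (alkene geometry in an enforced boat against an open transition state). On mechanism the chosen concerted shift is more secure. On step economy the alternative is better if its cascade runs to completion.

Key step: step 6

Remark on the chemistry: the stereochemical course was re-derived from the bicyclic boat and no structure needed correction. The cis acetal 8 is (2R,6R) and acid 11 is (2R,3S,4R); the descriptors become (3R,4R) in 12 and 13 and (3R,4S) from 14 onward only because substituent priorities change. The design changes concern generation of the ketene acetal (internal silyl quench, amine buffer, non-polar thermal stage) and merging of later steps.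

## Route

Step 1
Reactants: 1 but-3-yn-1-ol; 2 4-methoxybenzyl chloride
Product: 3 1-[(but-3-yn-1-yloxy)methyl]-4-methoxybenzene
Conditions: NaH, Bu4NI (cat.), THF/DMF, 0 °C → rt
Reagents that add atoms: none
Why: Williamson ether synthesis; the alkoxide forms far more readily than the acetylide and displaces the benzylic chloride, with iodide catalysis.

Step 2
Reactants: 3 1-[(but-3-yn-1-yloxy)methyl]-4-methoxybenzene
Product: 4 5-[(4-methoxyphenyl)methoxy]pent-2-ynal
Conditions: n-BuLi, THF, −78 °C; DMF, −78 → 0 °C; inverse quench into aq. KH2PO4
Reagents that add atoms: N,N-dimethylformamide, CN(C)C=O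
Why: Formylation of a lithium acetylide with DMF; the hemiaminal alkoxide persists until the buffered inverse quench, which should release the ynal without conjugate addition of dimethylamine.

Step 3
Reactants: 5 (R)-3-hydroxybutanoic acid
Product: 6 trimethylsilyl (3R)-3-(trimethylsilyloxy)butanoate
Conditions: Me3SiCl, Et3N, CH2Cl2, 0 °C → rt
Reagents that add atoms: chlorotrimethylsilane, C[Si](C)(C)Cl
Why: Exhaustive O-silylation of the hydroxyl and carboxyl groups; the stereocentre is not involved.

Step 4
Reactants: 4 5-[(4-methoxyphenyl)methoxy]pent-2-ynal; 6 trimethylsilyl (3R)-3-(trimethylsilyloxy)butanoate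
Product: 7 (2R,6R)-2-[4-[(4-methoxyphenyl)methoxy]but-1-yn-1-yl]-6-methyl-1,3-dioxan-4-one (cis)
Conditions: Me3SiOTf (5 mol %), CH2Cl2, −78 °C; pyridine quench
Reagents that add atoms: none
Why: Silyl-triflate-catalysed acetalisation of an aldehyde with a bis-silylated hydroxy acid, run under kinetic control at low temperature. Chair-like closure of the oxocarbenium ion should place the C2 substituent equatorial, cis to the 6-methyl group, so the existing carbinol centre sets the acetal centre as (R).

Step 5
Reactants: 7 (2R,6R)-2-[4-[(4-methoxyphenyl)methoxy]but-1-yn-1-yl]-6-methyl-1,3-dioxan-4-one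
Product: 8 (2R,6R)-2-[(1Z)-4-[(4-methoxyphenyl)methoxy]but-1-en-1-yl]-6-methyl-1,3-dioxan-4-one (cis)
Conditions: H2 (1 atm), Pd/CaCO3–Pb(OAc)2, quinoline, EtOAc, rt
Reagents that add atoms: none
Why: Lindlar semihydrogenation; syn delivery of hydrogen on the poisoned palladium surface gives the Z alkene. The acylal, the lactone and the benzyl-type ether should survive the deactivated catalyst if uptake is stopped after one equivalent.

Step 6
Reactants: 8 (2R,6R)-2-[(1Z)-4-[(4-methoxyphenyl)methoxy]but-1-en-1-yl]-6-methyl-1,3-dioxan-4-one
Product: 11 (2R,3S,4R)-4-[2-[(4-methoxyphenyl)methoxy]ethyl]-2-methyl-3,4-dihydro-2H-pyran-3-carboxylic acid, via cyclic trimethylsilyl ketene acetal 9 (not isolated), via trimethylsilyl ester 10 (not isolated)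
Conditions: LiN(iPr)2, Me3SiCl, Et3N, THF, −78 °C; then toluene, 70 °C; then aq. NaH2PO4
Reagents that add atoms: none
Why: LiN(iPr)2 removes a C5 proton of the lactone in the presence of Me3SiCl, so the enolate is O-silylated at once to the ring-locked ketene acetal 9 instead of expelling the β-acetal oxygen. On warming, 9 should undergo a concerted suprafacial [3,3] shift (Ireland–Claisen rearrangement): the ketene-acetal carbon (pyran C3) bonds to the far alkene carbon (pyran C4) while the acetal C–O(acyl) bond breaks with lone-pair assistance from the ring oxygen, giving silyl ester 10 and, after hydrolysis, acid 11. The closest known reaction type is the Ireland–Claisen ring contraction of alkenyl lactones, in particular the conversion of 6-alkenyl-1,4-dioxan-2-ones into dihydropyrans; here the allylic terminus is an acetal carbon, whose donor oxygen should lower the barrier. The dihydropyran ring is closed by the sigmatropic event itself (a ring contraction, not an exo or endo cyclisation), because the two-atom O–CHMe bridge between the reacting termini forces the six-atom array into a boat inside a bicyclo[2.2.2]octadiene-like transition state. C3 is controlled by the cis acetal: the tethered alkene can reach the enol carbon only from the face it shares with the methyl group, which leaves the carboxyl trans to methyl. C4 is controlled by the Z geometry: in the enforced boat the Z substituent points toward the O–CHMe bridge and ends trans to the carboxyl, whereas an E alkene would give the C4 epimer. The shift must outrun β-elimination, retro-[4+2] cleavage to a silyl crotonate and an enal, and ionisation of the acylal (which would scramble the alkene); the internal silyl quench at −78 °C, the amine-buffered non-polar medium and only moderate heat (needed because methyl and Z substituent are syn in the boat) are meant to secure this.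

Step 7
Reactants: 11 (2R,3S,4R)-4-[2-[(4-methoxyphenyl)methoxy]ethyl]-2-methyl-3,4-dihydro-2H-pyran-3-carboxylic acid
Product: 12 [(2R,3R,4R)-4-[2-[(4-methoxyphenyl)methoxy]ethyl]-2-methyl-3,4-dihydro-2H-pyran-3-yl]methanol
Conditions: LiAlH4, THF, 0 °C → rt
Reagents that add atoms: none
Why: Hydride reduction of a carboxylic acid through its carboxylate to the primary alcohol; the isolated enol ether and the ethers are inert and the carboxylate is not enolised, so C3 is kept. The crude acid should be used at once so that it cannot add to its own enol ether.

Step 8
Reactants: 12 [(2R,3R,4R)-4-[2-[(4-methoxyphenyl)methoxy]ethyl]-2-methyl-3,4-dihydro-2H-pyran-3-yl]methanol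
Product: 13 tert-butyl{[(2R,3R,4R)-4-[2-[(4-methoxyphenyl)methoxy]ethyl]-2-methyl-3,4-dihydro-2H-pyran-3-yl]methoxy}dimethylsilane
Conditions: TBSCl, imidazole, CH2Cl2, rt
Reagents that add atoms: tert-butyldimethylsilyl chloride, CC(C)(C)[Si](C)(C)Cl
Why: Imidazole-mediated silylation of a primary alcohol; the basic medium protects the enol ether.

Step 9
Reactants: 13 tert-butyl{[(2R,3R,4R)-4-[2-[(4-methoxyphenyl)methoxy]ethyl]-2-methyl-3,4-dihydro-2H-pyran-3-yl]methoxy}dimethylsilane
Product: 15 methyl (2R,3R,4S)-3-[(tert-butyldimethylsilyloxy)methyl]-4-[2-[(4-methoxyphenyl)methoxy]ethyl]-2-methyl-3,4-dihydro-2H-pyran-5-carboxylate, via trichloromethyl ketone 14 (not isolated)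
Conditions: Cl3CCOCl, pyridine, CH2Cl2, 0 °C → rt; then MeOH, Et3N, rt
Reagents that add atoms: trichloroacetyl chloride, ClC(Cl)(Cl)C(Cl)=O; methanol, CO
Why: The enol ether is acylated at its nucleophilic β-carbon C5 (Friedel–Crafts-type C-acylation of an enol ether followed by loss of the proton). The trichloromethyl ketone is then cleaved by methanol in a haloform-type substitution that expels the trichloromethyl anion as chloroform. Neither stage touches C2, C3 or C4, and the silyl and benzyl-type ethers tolerate amine bases.

Step 10
Reactants: 15 methyl (2R,3R,4S)-3-[(tert-butyldimethylsilyloxy)methyl]-4-[2-[(4-methoxyphenyl)methoxy]ethyl]-2-methyl-3,4-dihydro-2H-pyran-5-carboxylate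
Product: 16 methyl (2R,3R,4S)-3-[(tert-butyldimethylsilyloxy)methyl]-4-(2-hydroxyethyl)-2-methyl-3,4-dihydro-2H-pyran-5-carboxylate
Conditions: DDQ, CH2Cl2/pH 7 buffer, 0 °C
Reagents that add atoms: none
Why: Oxidative cleavage of the 4-methoxybenzyl ether by hydride abstraction and hydrolysis of the oxocarbenium ion; the ester-conjugated enol ether is too electron-poor to be oxidised and the buffer protects the silyl ether.

Step 11
Reactants: 16 methyl (2R,3R,4S)-3-[(tert-butyldimethylsilyloxy)methyl]-4-(2-hydroxyethyl)-2-methyl-3,4-dihydro-2H-pyran-5-carboxylate
Product: 17 2-[(2R,3R,4S)-3-[(tert-butyldimethylsilyloxy)methyl]-5-(methoxycarbonyl)-2-methyl-3,4-dihydro-2H-pyran-4-yl]acetic acid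
Conditions: TEMPO (cat.), PhI(OAc)2, MeCN/H2O, rt
Reagents that add atoms: water, O
Why: Oxoammonium-mediated oxidation of the primary alcohol to the aldehyde, whose hydrate is oxidised on to the acid in the same flask. The conditions are near neutral, so the silyl ether and the vinylogous carbonate should survive, and no stereocentre is α to the new carboxyl.

Step 12
Reactants: 18 hydroxytyrosol, 4-(2-hydroxyethyl)benzene-1,2-diol
Product: 19 tert-butyl{2-[3,4-bis(tert-butyldimethylsilyloxy)phenyl]ethoxy}dimethylsilane
Conditions: TBSCl, imidazole, DMF, rt
Reagents that add atoms: tert-butyldimethylsilyl chloride, CC(C)(C)[Si](C)(C)Cl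
Why: Exhaustive silylation of all three hydroxyl groups avoids any selective step on the catechol.

Step 13
Reactants: 19 tert-butyl{2-[3,4-bis(tert-butyldimethylsilyloxy)phenyl]ethoxy}dimethylsilane
Product: 20 2-[3,4-bis(tert-butyldimethylsilyloxy)phenyl]ethan-1-ol
Conditions: camphorsulfonic acid (cat.), MeOH/CH2Cl2, 0 °C
Reagents that add atoms: none
Why: Acid-catalysed methanolysis of silyl ethers is much faster at the more basic alkyl oxygen than at the aryl oxygens, so only the aliphatic silyl ether should be removed.

Step 14
Reactants: 17 2-[(2R,3R,4S)-3-[(tert-butyldimethylsilyloxy)methyl]-5-(methoxycarbonyl)-2-methyl-3,4-dihydro-2H-pyran-4-yl]acetic acid; 20 2-[3,4-bis(tert-butyldimethylsilyloxy)phenyl]ethan-1-ol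
Product: 21 methyl (2R,3R,4S)-4-[2-[2-[3,4-bis(tert-butyldimethylsilyloxy)phenyl]ethoxy]-2-oxoethyl]-3-[(tert-butyldimethylsilyloxy)methyl]-2-methyl-3,4-dihydro-2H-pyran-5-carboxylate
Conditions: DCC, DMAP (cat.), CH2Cl2, 0 °C → rt
Reagents that add atoms: none
Why: Steglich esterification; the O-acylisourea is passed on by DMAP to the unhindered primary alcohol under neutral conditions that spare aryl silyl ethers and the enol ether.

Step 15
Reactants: 21 methyl (2R,3R,4S)-4-[2-[2-[3,4-bis(tert-butyldimethylsilyloxy)phenyl]ethoxy]-2-oxoethyl]-3-[(tert-butyldimethylsilyloxy)methyl]-2-methyl-3,4-dihydro-2H-pyran-5-carboxylate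
Product: 22 methyl (2R,3R,4S)-4-[2-[2-(3,4-dihydroxyphenyl)ethoxy]-2-oxoethyl]-3-(hydroxymethyl)-2-methyl-3,4-dihydro-2H-pyran-5-carboxylate (target)
Conditions: Et3N·3HF, THF, 0 °C → rt, argon
Reagents that add atoms: none
Why: Fluoride-driven cleavage of the two aryl and one alkyl silyl ethers with a buffered, non-basic fluoride source. No phenoxide or alkoxide should build up, which is meant to suppress both catechol oxidation and attack of the C7 hydroxyl on the C9 ester.

## Compound list

1 | but-3-yn-1-ol | C#CCCO | starting material
2 | 4-methoxybenzyl chloride | COc1ccc(CCl)cc1 | starting material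
3 | 1-[(but-3-yn-1-yloxy)methyl]-4-methoxybenzene | C#CCCOCc1ccc(OC)cc1 | intermediate
4 | 5-[(4-methoxyphenyl)methoxy]pent-2-ynal | O=CC#CCCOCc1ccc(OC)cc1 | intermediate
5 | (R)-3-hydroxybutanoic acid | C[C@@H](O)CC(=O)O | starting material
6 | trimethylsilyl (3R)-3-(trimethylsilyloxy)butanoate | C[C@@H](O[Si](C)(C)C)CC(=O)O[Si](C)(C)C | intermediate
7 | (2R,6R)-2-[4-[(4-methoxyphenyl)methoxy]but-1-yn-1-yl]-6-methyl-1,3-dioxan-4-one | C[C@@H]1CC(=O)O[C@H](C#CCCOCc2ccc(OC)cc2)O1 | intermediate
8 | (2R,6R)-2-[(1Z)-4-[(4-methoxyphenyl)methoxy]but-1-en-1-yl]-6-methyl-1,3-dioxan-4-one | C[C@@H]1CC(=O)O[C@H](/C=C\CCOCc2ccc(OC)cc2)O1 | intermediate (key-step precursor)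
9 | (2R,4R)-2-[(1Z)-4-[(4-methoxyphenyl)methoxy]but-1-en-1-yl]-4-methyl-6-(trimethylsilyloxy)-4H-1,3-dioxine | C[C@@H]1C=C(O[Si](C)(C)C)O[C@H](/C=C\CCOCc2ccc(OC)cc2)O1 | intermediate (not isolated)
10 | trimethylsilyl (2R,3S,4R)-4-[2-[(4-methoxyphenyl)methoxy]ethyl]-2-methyl-3,4-dihydro-2H-pyran-3-carboxylate | C1=CO[C@H](C)[C@@H](C(=O)O[Si](C)(C)C)[C@@H]1CCOCc1ccc(OC)cc1 | intermediate (not isolated)
11 | (2R,3S,4R)-4-[2-[(4-methoxyphenyl)methoxy]ethyl]-2-methyl-3,4-dihydro-2H-pyran-3-carboxylic acid | C1=CO[C@H](C)[C@@H](C(=O)O)[C@@H]1CCOCc1ccc(OC)cc1 | intermediate (key-step product)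
12 | [(2R,3R,4R)-4-[2-[(4-methoxyphenyl)methoxy]ethyl]-2-methyl-3,4-dihydro-2H-pyran-3-yl]methanol | C1=CO[C@H](C)[C@@H](CO)[C@@H]1CCOCc1ccc(OC)cc1 | intermediate
13 | tert-butyl{[(2R,3R,4R)-4-[2-[(4-methoxyphenyl)methoxy]ethyl]-2-methyl-3,4-dihydro-2H-pyran-3-yl]methoxy}dimethylsilane | C1=CO[C@H](C)[C@@H](CO[Si](C)(C)C(C)(C)C)[C@@H]1CCOCc1ccc(OC)cc1 | intermediate
14 | 1-[(2R,3R,4S)-3-[(tert-butyldimethylsilyloxy)methyl]-4-[2-[(4-methoxyphenyl)methoxy]ethyl]-2-methyl-3,4-dihydro-2H-pyran-5-yl]-2,2,2-trichloroethan-1-one | ClC(Cl)(Cl)C(=O)C1=CO[C@H](C)[C@@H](CO[Si](C)(C)C(C)(C)C)[C@@H]1CCOCc1ccc(OC)cc1 | intermediate (not isolated)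
15 | methyl (2R,3R,4S)-3-[(tert-butyldimethylsilyloxy)methyl]-4-[2-[(4-methoxyphenyl)methoxy]ethyl]-2-methyl-3,4-dihydro-2H-pyran-5-carboxylate | COC(=O)C1=CO[C@H](C)[C@@H](CO[Si](C)(C)C(C)(C)C)[C@@H]1CCOCc1ccc(OC)cc1 | intermediate
16 | methyl (2R,3R,4S)-3-[(tert-butyldimethylsilyloxy)methyl]-4-(2-hydroxyethyl)-2-methyl-3,4-dihydro-2H-pyran-5-carboxylate | COC(=O)C1=CO[C@H](C)[C@@H](CO[Si](C)(C)C(C)(C)C)[C@@H]1CCO | intermediate
17 | 2-[(2R,3R,4S)-3-[(tert-butyldimethylsilyloxy)methyl]-5-(methoxycarbonyl)-2-methyl-3,4-dihydro-2H-pyran-4-yl]acetic acid | COC(=O)C1=CO[C@H](C)[C@@H](CO[Si](C)(C)C(C)(C)C)[C@@H]1CC(=O)O | intermediate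
18 | hydroxytyrosol, 4-(2-hydroxyethyl)benzene-1,2-diol | OCCc1ccc(O)c(O)c1 | starting material
19 | tert-butyl{2-[3,4-bis(tert-butyldimethylsilyloxy)phenyl]ethoxy}dimethylsilane | CC(C)(C)[Si](C)(C)OCCc1ccc(O[Si](C)(C)C(C)(C)C)c(O[Si](C)(C)C(C)(C)C)c1 | intermediate
20 | 2-[3,4-bis(tert-butyldimethylsilyloxy)phenyl]ethan-1-ol | OCCc1ccc(O[Si](C)(C)C(C)(C)C)c(O[Si](C)(C)C(C)(C)C)c1 | intermediate
21 | methyl (2R,3R,4S)-4-[2-[2-[3,4-bis(tert-butyldimethylsilyloxy)phenyl]ethoxy]-2-oxoethyl]-3-[(tert-butyldimethylsilyloxy)methyl]-2-methyl-3,4-dihydro-2H-pyran-5-carboxylate | COC(=O)C1=CO[C@H](C)[C@@H](CO[Si](C)(C)C(C)(C)C)[C@@H]1CC(=O)OCCc1ccc(O[Si](C)(C)C(C)(C)C)c(O[Si](C)(C)C(C)(C)C)c1 | intermediate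
22 | methyl (2R,3R,4S)-4-[2-[2-(3,4-dihydroxyphenyl)ethoxy]-2-oxoethyl]-3-(hydroxymethyl)-2-methyl-3,4-dihydro-2H-pyran-5-carboxylate | COC(=O)C1=CO[C@H](C)[C@@H](CO)[C@@H]1CC(=O)OCCc1ccc(O)c(O)c1 | target

## Step count and least certain steps

Total: 15 steps. Longest linear sequence: 12 steps (steps 1, 2, 4, 5, 6, 7, 8, 9, 10, 11, 14, 15). Steps 3, 12 and 13 are side branches.

Step 6 (key step). The most likely failures are processes that compete with the shift. The lithium enolate may expel the β-acetal oxygen before it is silylated. On heating, the ketene acetal may fragment by retro-[4+2] cleavage, or the acylal may ionise, which would scramble the alkene geometry and therefore C4. The syn contact between the methyl group and the Z substituent raises the barrier of the wanted shift and gives these processes room.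
Fallback, from 8 back to 11: give up the thermal pericyclic step for a stepwise polar ring contraction at low temperature. The ketene acetal 9 would be made by soft enolisation (Me3SiOTf, Et3N, CH2Cl2, −78 °C), so no lithium enolate is formed. A catalytic amount of Me3SiOTf would then silylate the ring oxygen of the ketene acetal and ionise the acylal to an α,β-unsaturated oxocarbenium ion tethered to a bis-silyl ketene acetal. This should close at the γ-carbon in an intramolecular Mukaiyama–Michael addition (the bond-forming logic of the Petasis–Ferrier rearrangement) to give 10 and, after hydrolysis, 11. In this mode C3 could be corrected afterwards by base equilibration of an ester of 11 toward the all-trans isomer. C4 would rest on a chair-like closure with the arm equatorial and would have to be checked. This fallback makes no compound beyond those listed (F0).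

Step 4. What may go wrong is weak discrimination between the two faces of the oxocarbenium ion, because an alkynyl group is sterically small, giving cis/trans mixtures at the acetal carbon. Partial loss of the 4-methoxybenzyl group or oligomerisation of the ynal under the silyl triflate is also possible.
Fallback, from 4 and 5 back to 7: replace kinetic silyl-transfer acetalisation by a thermodynamically controlled transacetalisation. Ynal 4 would be converted (HC(OMe)3, MeOH, pyridinium p-toluenesulfonate) into the dimethyl acetal 1-[(5,5-dimethoxypent-3-yn-1-yloxy)methyl]-4-methoxybenzene F1. F1 would be heated with free acid 5 and a catalytic sulfonic acid in benzene with removal of methanol over 5 Å sieves. The equilibrating conditions should funnel the material to the diequatorial cis acetal 7, and any trans isomer could be recycled.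

Step 9. What may go wrong is slow or incomplete C-acylation, because C5 lies next to the branched C4. Addition of hydrogen chloride across the enol ether or loss of the silyl group may then take over.
Fallback, from 13 back to 15: install the ester by halogenation and carbonylation instead of acylation and haloform cleavage. Direct C5 iodination of the enol ether (N-iodosuccinimide, AgNO3 cat., MeCN) would give tert-butyl{[(2R,3R,4S)-5-iodo-4-[2-[(4-methoxyphenyl)methoxy]ethyl]-2-methyl-3,4-dihydro-2H-pyran-3-yl]methoxy}dimethylsilane F2. Palladium-catalysed methoxycarbonylation (Pd(OAc)2, 1,3-bis(diphenylphosphino)propane, CO 1 atm, MeOH, Et3N, DMF, 60 °C) should then give 15.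

Step 15. What may go wrong is acyl transfer: once C7–OH is free it can attack the C9 ester and close the δ-lactone with loss of the phenethyl alcohol. The aryl silyl ethers may also be cleaved incompletely under a mild fluoride source, and the catechol may oxidise if the medium becomes basic.
Fallback, from 17 and 18 back to 22: avoid protecting the catechol at all. A Mitsunobu esterification of acid 17 with unprotected 18 (PPh3, diisopropyl azodicarboxylate, THF, 0 °C) activates only the aliphatic hydroxyl, and the carboxylate, being far more acidic than the phenols, acts as the nucleophile. This would give methyl (2R,3R,4S)-3-[(tert-butyldimethylsilyloxy)methyl]-4-[2-[2-(3,4-dihydroxyphenyl)ethoxy]-2-oxoethyl]-2-methyl-3,4-dihydro-2H-pyran-5-carboxylate F3. Only one alkyl silyl ether then remains, and it should fall under mildly acidic fluoride (HF·pyridine, pyridine/THF, 0 °C) to give 22.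

## Further compounds

F0 | step 6 | none | none
F1 | step 4 | 1-[(5,5-dimethoxypent-3-yn-1-yloxy)methyl]-4-methoxybenzene | COC(OC)C#CCCOCc1ccc(OC)cc1
F2 | step 9 | tert-butyl{[(2R,3R,4S)-5-iodo-4-[2-[(4-methoxyphenyl)methoxy]ethyl]-2-methyl-3,4-dihydro-2H-pyran-3-yl]methoxy}dimethylsilane | IC1=CO[C@H](C)[C@@H](CO[Si](C)(C)C(C)(C)C)[C@@H]1CCOCc1ccc(OC)cc1
F3 | step 15 | methyl (2R,3R,4S)-3-[(tert-butyldimethylsilyloxy)methyl]-4-[2-[2-(3,4-dihydroxyphenyl)ethoxy]-2-oxoethyl]-2-methyl-3,4-dihydro-2H-pyran-5-carboxylate | COC(=O)C1=CO[C@H](C)[C@@H](CO[Si](C)(C)C(C)(C)C)[C@@H]1CC(=O)OCCc1ccc(O)c(O)c1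
A1 | alternative 1 | tert-butyl 2-[1,2-trans-2,3-trans-2-(tert-butyldimethylsilyloxymethyl)-3-methyl-4-oxocyclopentyl]acetate | C1C(=O)[C@H](C)[C@@H](CO[Si](C)(C)C(C)(C)C)[C@@H]1CC(=O)OC(C)(C)C
A2 | alternative 1 | tert-butyl 2-[2,3-trans-3,4-trans-3-(tert-butyldimethylsilyloxymethyl)-2-methyl-6-oxotetrahydropyran-4-yl]acetate | C1C(=O)O[C@H](C)[C@@H](CO[Si](C)(C)C(C)(C)C)[C@@H]1CC(=O)OC(C)(C)C
A3 | alternative 2 | methyl (3S,4E)-4-formyl-2-(hydroxymethylidene)-3-[2-[(4-methoxyphenyl)methoxy]ethyl]hex-4-enoate | COC(=O)C(=CO)[C@@H](CCOCc1ccc(OC)cc1)/C(C=O)=C\C
A4 | alternative 2 | methyl 2,3-trans-3,4-trans-3-formyl-4-[2-[(4-methoxyphenyl)methoxy]ethyl]-2-methyl-3,4-dihydro-2H-pyran-5-carboxylate | COC(=O)C1=CO[C@H](C)[C@@H](C=O)[C@@H]1CCOCc1ccc(OC)cc1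
A5 | alternative 3 | 2-[3,4-bis(tert-butyldimethylsilyloxy)phenyl]ethyl (2E,4R,5R)-4-(tert-butyldimethylsilyloxymethyl)-5-hydroxyhex-2-enoate | C[C@@H](O)[C@@H](CO[Si](C)(C)C(C)(C)C)/C=C/C(=O)OCCc1ccc(O[Si](C)(C)C(C)(C)C)c(O[Si](C)(C)C(C)(C)C)c1
A6 | alternative 3 | methyl propiolate | C#CC(=O)OC
A7 | alternative 3 | methyl (2R,3R,4S)-4-[2-[2-[3,4-bis(tert-butyldimethylsilyloxy)phenyl]ethoxy]-2-oxoethyl]-3-[(tert-butyldimethylsilyloxy)methyl]-2-methyl-3,4-dihydro-2H-pyran-5-carboxylate (identical with 21) | COC(=O)C1=CO[C@H](C)[C@@H](CO[Si](C)(C)C(C)(C)C)[C@@H]1CC(=O)OCCc1ccc(O[Si](C)(C)C(C)(C)C)c(O[Si](C)(C)C(C)(C)C)c1
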